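**Retrosynthetic overview**
1. Target 14 ⇐ regioselective mono-O-acetylation (less hindered 4-OH) of catechol 13 ⇐ bis-MOM ether 12.
2. Key step: the Ar(A)–CH2 bond is made by B-alkyl Suzuki–Miyaura coupling (sp2–sp3) of aryl triflate 10 with the 9-BBN adduct of styrene 4; no stilbene is made and nothing is hydrogenated next to the prenyl group.
3. Ring A piece 10 comes from two successive C–H functionalisations of 1,3-dimethoxybenzene: directed ortho-metalation/prenylation at C2, then sterically controlled Ir C–H borylation/oxidation at C5.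
4. Ring B piece 4 comes from 2,3,4-trihydroxybenzaldehyde: 3,4-bis-MOM protection, 2-O-methylation, methylenation.
5. No ring is formed: both benzene rings are bought, and A and B are joined in step 7.

Assumption: the target has no stereocentre and no E/Z element (achiral), so "single enantiomer" needs no stereocontrol; reagents are given by name and SMILES and are not numbered.

**Route**

Step 1
Reactants: 1 2,3,4-trihydroxybenzaldehyde
Product: 2 2-hydroxy-3,4-bis(methoxymethoxy)benzaldehyde
Conditions: MOMCl (2.1 equiv), K2CO3 (3 equiv), acetone, 0 °C to rt, N2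
Reagents that add atoms: chloromethyl methyl ether (MOMCl), COCCl
Why: Williamson-type O-alkylation (MOM protection); the 2-OH is tied up in the intramolecular hydrogen bond to the aldehyde C=O and is the least reactive, so the 4-OH (para to CHO, most acidic) and the 3-OH are etherified.

Step 2
Reactants: 2 2-hydroxy-3,4-bis(methoxymethoxy)benzaldehyde
Product: 3 2-methoxy-3,4-bis(methoxymethoxy)benzaldehyde
Conditions: MeI (1.5 equiv), K2CO3 (2 equiv), DMF, 40 °C
Reagents that add atoms: iodomethane, CI
Why: Williamson O-methylation of the one remaining (chelated) phenol in a polar aprotic solvent; MOM acetals are stable to base.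

Step 3
Reactants: 3 2-methoxy-3,4-bis(methoxymethoxy)benzaldehyde
Product: 4 1-ethenyl-2-methoxy-3,4-bis(methoxymethoxy)benzene
Conditions: Ph3PCH3Br (1.3 equiv), KOt-Bu (1.25 equiv), THF, 0 °C to rt
Reagents that add atoms: methyltriphenylphosphonium bromide, C[P+](c1ccccc1)(c1ccccc1)c1ccccc1.[Br-]
Why: Wittig methylenation of an aryl aldehyde with the non-stabilised ylide; it is used only to make a terminal styrene, and the aldehyde is the only electrophile present.

Step 4
Reactants: 5 1,3-dimethoxybenzene
Product: 7 1,3-dimethoxy-2-(3-methylbut-2-en-1-yl)benzene, via (2,6-dimethoxyphenyl)lithium 6 (not isolated)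
Conditions: n-BuLi (1.1 equiv), THF, 0 °C to rt, 2 h; then prenyl bromide (1.2 equiv), −78 °C to rt
Reagents that add atoms: prenyl bromide (1-bromo-3-methylbut-2-ene), CC(C)=CCBr
Why: Directed ortho-metalation at the C–H flanked by two methoxy groups, then SN2 alkylation of the aryllithium with the primary allylic bromide.

Step 5
Reactants: 7 1,3-dimethoxy-2-(3-methylbut-2-en-1-yl)benzene
Product: 9 3,5-dimethoxy-4-(3-methylbut-2-en-1-yl)phenol, via aryl pinacol boronate 8 (not isolated)
Conditions: [Ir(OMe)(cod)]2 (1.5 mol%), dtbpy (3 mol%), B2pin2 (0.6 equiv), THF, 80 °C; then 30% H2O2, aq NaOH, 0 °C to rt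
Reagents that add atoms: hydrogen peroxide, OO
Why: Hartwig–Miyaura Ir-catalysed C–H borylation is sterically controlled and goes to C5, the only ring C–H without an ortho substituent; the trisubstituted prenyl alkene has no accessible vinylic C–H and is a poor hydroboration substrate, and the one-pot alkaline peroxide oxidation of the C–B bond (1,2-aryl shift) does not touch an unactivated alkene.

Step 6
Reactants: 9 3,5-dimethoxy-4-(3-methylbut-2-en-1-yl)phenol
Product: 10 3,5-dimethoxy-4-(3-methylbut-2-en-1-yl)phenyl trifluoromethanesulfonate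
Conditions: PhNTf2 (1.1 equiv), Et3N (1.5 equiv), DMAP (cat.), CH2Cl2, rt
Reagents that add atoms: N-phenylbis(trifluoromethanesulfonimide) (PhNTf2), O=S(=O)(N(c1ccccc1)S(=O)(=O)C(F)(F)F)C(F)(F)F
Why: O-sulfonylation (triflation) of the phenol with a mild triflyl donor that attacks neither the alkene nor the electron-rich ring.

Step 7
Reactants: 4 1-ethenyl-2-methoxy-3,4-bis(methoxymethoxy)benzene; 10 3,5-dimethoxy-4-(3-methylbut-2-en-1-yl)phenyl trifluoromethanesulfonate
Product: 12 1,3-dimethoxy-5-{2-[2-methoxy-3,4-bis(methoxymethoxy)phenyl]ethyl}-2-(3-methylbut-2-en-1-yl)benzene, via B-alkyl-9-BBN borane 11 (not isolated)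
Conditions: 4 (1.4 equiv), 9-BBN (1.3 equiv, 0.5 M in THF), 0 °C to rt, 3 h; then 10 (1.0 equiv), PdCl2(dppf)·CH2Cl2 (5 mol%), 3 M aq K3PO4 (3 equiv), DMF, 60 °C
Reagents that add atoms: none
Why: Anti-Markovnikov hydroboration of the styrene with 9-BBN followed by B-alkyl Suzuki–Miyaura coupling with the aryl triflate gives the CH2CH2 bridge directly; the styrene is in excess over 9-BBN, so no B–H is left when prenyl-bearing 10 is added, and dppf favours reductive elimination over β-hydride elimination.

Step 8
Reactants: 12 1,3-dimethoxy-5-{2-[2-methoxy-3,4-bis(methoxymethoxy)phenyl]ethyl}-2-(3-methylbut-2-en-1-yl)benzene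
Product: 13 4-{2-[3,5-dimethoxy-4-(3-methylbut-2-en-1-yl)phenyl]ethyl}-3-methoxybenzene-1,2-diol
Conditions: conc. HCl (cat.), MeOH, rt to 40 °C
Reagents that add atoms: none
Why: Acid-catalysed acetal methanolysis removes both MOM groups; the prenyl group has methoxy (not hydroxy) neighbours, so it cannot cyclise to a chroman, and it survives dilute methanolic HCl at this temperature.

Step 9
Reactants: 13 4-{2-[3,5-dimethoxy-4-(3-methylbut-2-en-1-yl)phenyl]ethyl}-3-methoxybenzene-1,2-diol
Product: 14 4-{2-[3,5-dimethoxy-4-(3-methylbut-2-en-1-yl)phenyl]ethyl}-2-hydroxy-3-methoxyphenyl acetate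
Conditions: Ac2O (1.0 equiv), pyridine, CH2Cl2, −20 to 0 °C
Reagents that add atoms: acetic anhydride, CC(=O)OC(C)=O
Why: Regioselective O-acylation of a catechol: the 4-OH is the less hindered hydroxyl, whereas the 3-OH is flanked by two oxygen substituents and hydrogen-bonded to the 2-OMe; the 4-O-acetate with a guaiacol-type hydrogen-bonded 3-OH is also the isomer favoured if the acetyl group migrates.

**Compound list**
1 | 2,3,4-trihydroxybenzaldehyde | O=Cc1ccc(O)c(O)c1O | starting material
2 | 2-hydroxy-3,4-bis(methoxymethoxy)benzaldehyde | O=Cc1ccc(OCOC)c(OCOC)c1O | intermediate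
3 | 2-methoxy-3,4-bis(methoxymethoxy)benzaldehyde | O=Cc1ccc(OCOC)c(OCOC)c1OC | intermediate
4 | 1-ethenyl-2-methoxy-3,4-bis(methoxymethoxy)benzene | C=Cc1ccc(OCOC)c(OCOC)c1OC | intermediate
5 | 1,3-dimethoxybenzene | COc1cccc(OC)c1 | starting material
6 | (2,6-dimethoxyphenyl)lithium | [Li]c1c(OC)cccc1OC | intermediate (not isolated)
7 | 1,3-dimethoxy-2-(3-methylbut-2-en-1-yl)benzene | COc1cccc(OC)c1CC=C(C)C | intermediate
8 | 2-[3,5-dimethoxy-4-(3-methylbut-2-en-1-yl)phenyl]-4,4,5,5-tetramethyl-1,3,2-dioxaborolane | COc1cc(B2OC(C)(C)C(C)(C)O2)cc(OC)c1CC=C(C)C | intermediate (not isolated)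
9 | 3,5-dimethoxy-4-(3-methylbut-2-en-1-yl)phenol | COc1cc(O)cc(OC)c1CC=C(C)C | intermediate
10 | 3,5-dimethoxy-4-(3-methylbut-2-en-1-yl)phenyl trifluoromethanesulfonate | COc1cc(OS(=O)(=O)C(F)(F)F)cc(OC)c1CC=C(C)C | intermediate
11 | 9-{2-[2-methoxy-3,4-bis(methoxymethoxy)phenyl]ethyl}-9-borabicyclo[3.3.1]nonane | COCOc1ccc(CCB2C3CCCC2CCC3)c(OC)c1OCOC | intermediate (not isolated)
12 | 1,3-dimethoxy-5-{2-[2-methoxy-3,4-bis(methoxymethoxy)phenyl]ethyl}-2-(3-methylbut-2-en-1-yl)benzene | COc1cc(CCc2ccc(OCOC)c(OCOC)c2OC)cc(OC)c1CC=C(C)C | intermediate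
13 | 4-{2-[3,5-dimethoxy-4-(3-methylbut-2-en-1-yl)phenyl]ethyl}-3-methoxybenzene-1,2-diol | COc1cc(CCc2ccc(O)c(O)c2OC)cc(OC)c1CC=C(C)C | intermediate
14 | 4-{2-[3,5-dimethoxy-4-(3-methylbut-2-en-1-yl)phenyl]ethyl}-2-hydroxy-3-methoxyphenyl acetate (CNP0143232.0) | COc1cc(CCc2ccc(OC(C)=O)c(O)c2OC)cc(OC)c1CC=C(C)C | target

**Step count and risks**
Total steps: 9. Longest linear sequence: 6 (steps 1, 2, 3, 7, 8, 9, or equally 4, 5, 6, 7, 8, 9).

The three steps most likely to fail are steps 5, 7 and 9.

Step 5 (Ir borylation next to the prenyl alkene). The Ir–H/HBpin system could isomerise or hydroborate the alkene. The fallback avoids C–H borylation altogether; it sets out from styrene 4 (through its borane 11) and comes back to the route at 12. Bought 1-bromo-3,5-dimethoxybenzene F1 is deprotonated with LDA (THF, −78 °C) between the two methoxy groups, where both oxygens hold the lithium, to give (4-bromo-2,6-dimethoxyphenyl)lithium F2. This regiochemistry is the uncertain point of the fallback, because the C–H next to bromine competes and n-BuLi cannot be used (it would exchange the bromine). F2 is alkylated in the same flask with prenyl bromide to 5-bromo-1,3-dimethoxy-2-(3-methylbut-2-en-1-yl)benzene F3. F3 then replaces triflate 10 in the B-alkyl Suzuki coupling with 11 (PdCl2(dppf), aq K3PO4, THF/DMF, 60 °C) and gives 12.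

Step 7 (sp2–sp3 Suzuki coupling). It may suffer from protodeboronation, β-hydride elimination or triflate hydrolysis. The fallback joins the same two pieces by sp2–sp2 chemistry, setting out from 4 and 10 and coming back at 12. A Heck reaction under halide-containing conditions (Pd(OAc)2, P(o-tol)3, n-Bu4NCl, K2CO3, DMF, 90 °C, neutral pathway for β-arylation) gives 1,3-dimethoxy-5-{(E)-2-[2-methoxy-3,4-bis(methoxymethoxy)phenyl]ethenyl}-2-(3-methylbut-2-en-1-yl)benzene F4. Its 1,2-disubstituted C=C is then reduced with diimide (2-nitrobenzenesulfonyl hydrazide, Et3N, CH2Cl2, rt), which reacts much more slowly with the trisubstituted prenyl alkene, to give 12.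

Step 9 (regioselective mono-acetylation). It can give some diacetate and some 3-O-acetyl isomer. The fallback sets out from 13 and comes back at 14, delivering exactly one acetyl group through a cyclic orthoester. Catechol 13 is condensed with trimethyl orthoacetate (PPTS cat., toluene, 4 Å MS) to 5-{2-[3,5-dimethoxy-4-(3-methylbut-2-en-1-yl)phenyl]ethyl}-2,4-dimethoxy-2-methyl-1,3-benzodioxole F5, which is racemic at the orthoester carbon; that centre is lost again. Mild hydrolysis (AcOH/H2O/THF, 0 °C) opens F5 through the cyclic hemi-orthoester to the monoacetate. No diacetate can form, and any 3-O-acetate equilibrates through the same intermediate to the less hindered 4-O-acetate 14.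

**Further compounds**
F1 | step 5 | 1-bromo-3,5-dimethoxybenzene (bought) | COc1cc(Br)cc(OC)c1
F2 | step 5 | (4-bromo-2,6-dimethoxyphenyl)lithium (not isolated) | [Li]c1c(OC)cc(Br)cc1OC
F3 | step 5 | 5-bromo-1,3-dimethoxy-2-(3-methylbut-2-en-1-yl)benzene | COc1cc(Br)cc(OC)c1CC=C(C)C
F4 | step 7 | 1,3-dimethoxy-5-{(E)-2-[2-methoxy-3,4-bis(methoxymethoxy)phenyl]ethenyl}-2-(3-methylbut-2-en-1-yl)benzene | COc1cc(/C=C/c2ccc(OCOC)c(OCOC)c2OC)cc(OC)c1CC=C(C)C
F5 | step 9 | 5-{2-[3,5-dimethoxy-4-(3-methylbut-2-en-1-yl)phenyl]ethyl}-2,4-dimethoxy-2-methyl-1,3-benzodioxole (racemic at C2) | COc1cc(CCc2ccc3OC(C)(OC)Oc3c2OC)cc(OC)c1CC=C(C)C
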